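Take 2 equivalents of reagent off the charge before you reckon with it. The runs read triple product only, so I solve the flask at its two ends and join them. Early on, I assume, the substrate quickly takes up two reagents and rests mostly as bis adduct, the resting state. Later, I assume, the third addition creeps along with reagent in excess, pseudo-first-order in bis adduct, its rate proportional to the free reagent and triple product about linear in time.

| flask | substrate | reagent | remark | time |
|---|---|---|---|---|
| blue | 0.060 M | 0.24 M | run made earlier |  |
| red | 0.060 M | 0.35 M | run made earlier |  |
| north | 0.060 M | 0.300 M |  | 5.0 min |
| south-west | 0.060 M | 0.390 M |  | 5.0 min |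

| run | time / min | triple product / % |
|---|---|---|
| blue | 0.250 | 0.4 |
| blue | 0.417 | 0 |
| blue | 0.667 | 0.2 |
| blue | 1.00 | 0.6 |
| blue | 1.50 | 1.4 |
| blue | 2.50 | 2.3 |
| blue | 4.00 | 8.1 |
| red | 0.250 | 0.3 |
| red | 0.417 | 1.7 |
| red | 0.667 | 2.7 |
| red | 1.00 | 2.9 |
| red | 1.50 | 1.2 |
| red | 2.50 | 9.3 |
| red | 4.00 | 16.7 |

(scatter of a reading: 1 percentage point)

- in percentages every species weighs as the substrate in it: one homo dimer counts as two
- for triple product the crystals are counted in
- as a solid, counted per litre of solution: crystals
- the earlier runs were read with a standard deviation of 1 percentage point
- steps that have been proposed: substrate + reagent -> mono adduct; reagent + mono adduct -> bis adduct; reagent + bis adduct -> triple product; reagent + triple product <-> tetra adduct; 2 substrate -> homo dimer; crystals <-> triple product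

1. which of the two there is more of at the end, north (tetra adduct / triple product)
2. which of the two there is more of at the end, south-west (tetra adduct / triple product)
3. final triple product, as a percentage of the substrate charged, in north
4. final triple product, as a percentage of the substrate charged, in south-west

Joined, I take triple product as a constant times excess times time, the excess being the equivalents charged minus 2. Blue has 2.00 equivalents of excess and red 3.83. Their last readings, divided by excess and time, give 0.0101 min⁻¹ and 0.0109 min⁻¹. The mean is the climb constant 0.0105 min⁻¹, the fraction of the charge turned into triple product per minute and per equivalent of excess, with substrate held at 0.060 M. North has 3.00 equivalents of excess, so I expect 15.8%. South-west has 4.50, so I expect 23.6%.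

The second way assumes no stoichiometry. I extend each run to 5.0 min along its own last climb, which gives 12.0% for blue and 21.6% for red, then draw a straight line across the reagent charge. That gives 17.2% for north and 25.1% for south-west, about 1.4 percentage points above the first way. This way cheats a little: its climb is a difference of two readings, and the extension carries the scatter of 1 point about 1.80 times over. So I commit to the first way.

The forecast gives 20% for north and, “with some allowance for reagent depletion”, 30% for south-west, and puts triple product ahead of tetra adduct in both. My numbers stand lower, and there we differ. No run reads tetra adduct, so I have no reckoning of my own on that mark and take the forecast's.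

North holds 15.8% of triple product and south-west 22.9%, against my 15.8% and 23.6%. Tetra adduct holds 1.30% in north and 2.11% in south-west, so triple product stays ahead in both.

    substrate + reagent → mono adduct (k = 0.143 L mol⁻¹ s⁻¹)
    reagent + mono adduct → bis adduct (k = 0.170 L mol⁻¹ s⁻¹)
    reagent + bis adduct → triple product (k = 0.00458 L mol⁻¹ s⁻¹)
    reagent + triple product ⇌ tetra adduct (K = 4.79 L mol⁻¹, k = 0.0238 L mol⁻¹ s⁻¹)
    2 substrate → homo dimer (k = 0.127 L mol⁻¹ s⁻¹)
    crystals ⇌ triple product, rate k6*(cs6 - [triple product]) while solid is left; crystals form when [triple product] > cs6 (solubility = 0.790 mM, k = 0.0954 s⁻¹)

Now take the neighbour of north charged with 0.51 M of reagent, 8.50 equiv. Its excess is 6.50 equivalents, so the climb constant gives 34.1% at 5.0 min. That flask holds 31.5% of triple product, with 55.5% still bis adduct.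

Readings and results are calculated for an exercise, and the scatter is random.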